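In calamenene numbering (C1 methyl, C4 isopropyl, C4a/C8a fusion carbons, C8 OH; primes for the half joined through C5'), the plan rests on one feature. In both aromatic rings the OH carbon C8 (C8') is the direct neighbour of fusion carbon C8a (C8a'), and the biaryl bond runs from C7 (ortho to OH) to C5' (para to OH, next to C4a'). C4a–C5–C6–C7 and C4a'–C5'–C6'–C7' can therefore be read as the carbons of two furans joined alpha to beta, and C8a–C8 and C8a'–C8' as two terminal alkynes.
Final disconnection: C4a–C8a and C7–C8 in unit A, C4a'–C8a' and C7'–C8' in unit B. This opens both benzene rings and both carbocycles at once and leads to the isomeric bis(alkynyl)-2,3'-bifuran 21.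
21 is traced to bis-acetal 19 (on both arms acetal, then aldehyde, then alkyne), and 19 to a Negishi coupling of alpha-zincated furan 18 with beta-iodofuran 16.
Both furans go back to one 3-alkyne-1,2-diol 14 (cyclodehydration gives 15, iodocyclisation gives 16). Building the rings from the alkyne fixes the chain/methyl/link pattern; substitution or lithiation of 3-methylfuran, which goes to or mixes in the position next to methyl, would not deliver it, least of all the beta link of furan B.
C1/C4 and C1'/C4' come from (+)-menthol: the trans-1-methyl-4-isopropyl carbocycle of each half is the p-menthane ring, opened at the future C4a–C8a bond by ozonolysis of the kinetic enol silane of (+)-menthone. Ring order: two furans (steps 7 and 8), then all four target rings in step 12.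

Key step: step 12

Assumption: the given structure fixes C1, C4, C1' and C4' but not the sense of the hindered C7–C5' axis, so either atropisomer counts as the target; should both form, they are to be separated by chromatography.

Step 1
Reactants: 1 (1S,2R,5S)-(+)-menthol
Product: 2 (2R,5S)-(+)-menthone
Conditions: NaOCl (aq), TEMPO (1 mol %), KBr (10 mol %), NaHCO3, CH2Cl2–H2O, 0 °C
Reagents that add atoms: none
Why: The oxoammonium (TEMPO/hypochlorite, Anelli) oxidation turns the secondary alcohol into the ketone at 0 °C in a bicarbonate buffer, which is too mild to enolise the product, so the isopropyl centre C2 and the methyl centre C5 of the chiral-pool material are carried over unchanged.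

Step 2
Reactants: 2 (2R,5S)-(+)-menthone
Product: 4 trimethyl{[(3S,6R)-3-methyl-6-(propan-2-yl)cyclohex-1-en-1-yl]oxy}silane, via lithium enolate 3 (not isolated)
Conditions: LiN(iPr)2 (1.1 equiv), THF, −78 °C; Me3SiCl, −78 → 0 °C; cold aq. NaHCO3, pentane
Reagents that add atoms: chlorotrimethylsilane, C[Si](C)(C)Cl
Why: Kinetic deprotonation by the bulky amide takes a proton of the open C6 methylene rather than the C2 methine beside isopropyl, and O-silylation traps the less substituted enolate (kinetic silyl enol ether formation), so C2 is never planarised.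

Step 3
Reactants: 4 trimethyl{[(3S,6R)-3-methyl-6-(propan-2-yl)cyclohex-1-en-1-yl]oxy}silane
Product: 6 (2R,5S)-6,6-dimethoxy-5-methyl-2-(propan-2-yl)hexanoic acid, via aldehyde acid 5 (not isolated)
Conditions: O3, CH2Cl2–MeOH (5:1), −78 °C; Me2S, −78 °C → rt; then HC(OMe)3, TsOH·H2O (5 mol %), rt; extraction at pH 5, used crude
Reagents that add atoms: ozone, [O-][O+]=O; trimethyl orthoformate, COC(OC)OC
Why: Ozonolysis of the only alkene, the electron-rich enol silane, with reductive work-up cuts the menthane C1–C6 bond into a silyl ester (cleaved by methanol to the acid) and an aldehyde, which acid-catalysed exchange with orthoformate masks at once as its dimethyl acetal, so the epimerisable alpha-methyl aldehyde is never stored and both stereocentres stay spectators.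

Step 4
Reactants: 6 (2R,5S)-6,6-dimethoxy-5-methyl-2-(propan-2-yl)hexanoic acid
Product: 7 methyl (2R,5S)-6,6-dimethoxy-5-methyl-2-(propan-2-yl)hexanoate
Conditions: MeI, K2CO3, DMF, rt
Reagents that add atoms: iodomethane, CI
Why: SN2 O-alkylation of the carboxylate under a weak base touches neither the acetal nor the alpha centre, and any ester already formed in the acidic methanol of step 3 is the same compound.

Step 5
Reactants: 7 methyl (2R,5S)-6,6-dimethoxy-5-methyl-2-(propan-2-yl)hexanoate; 8 dimethyl (1-diazo-2-oxopropyl)phosphonate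
Product: 10 (3R,6S)-7,7-dimethoxy-6-methyl-3-(propan-2-yl)hept-1-yne, via aldehyde 9 (not isolated)
Conditions: iBu2AlH (1.1 equiv), CH2Cl2, −78 °C; MeOH; then K2CO3, 8, −78 °C → rt; aq. potassium sodium tartrate
Reagents that add atoms: dimethyl (1-diazo-2-oxopropyl)phosphonate 8, COP(=O)(OC)C(=[N+]=[N-])C(C)=O
Why: The aluminium hemiacetal of the hindered ester holds at −78 °C and releases aldehyde 9 only after the methanol quench, where the diazomethylphosphonate anion made from 8 converts it into the terminal alkyne (one-pot ester reduction and Ohira–Bestmann homologation), a process that for alpha-alkyl aldehydes should outrun enolisation, so the isopropyl centre is kept.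

Step 6
Reactants: 10 (3R,6S)-7,7-dimethoxy-6-methyl-3-(propan-2-yl)hept-1-yne; 11 1-[(tert-butyldimethylsilyl)oxy]propan-2-one
Product: 14 (5R,8S)-9,9-dimethoxy-2,8-dimethyl-5-(propan-2-yl)non-3-yne-1,2-diol (both C2 epimers), via lithium acetylide 12 (not isolated), via silyl ether alkoxide 13 (not isolated)
Conditions: n-BuLi (1.05 equiv), THF, −78 °C; 11, −78 → 0 °C; Bu4NF (1.5 equiv), 0 °C → rt; H2O
Reagents that add atoms: 1-[(tert-butyldimethylsilyl)oxy]propan-2-one 11, CC(=O)CO[Si](C)(C)C(C)(C)C
Why: 1,2-Addition of the lithium acetylide to the alpha-silyloxy ketone and fluoride desilylation in the same flask give the 3-alkyne-1,2-diol; the new carbinol centre forms without control, which is harmless because it becomes an sp2 furan carbon in steps 7 and 8.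

Step 7
Reactants: 14 (5R,8S)-9,9-dimethoxy-2,8-dimethyl-5-(propan-2-yl)non-3-yne-1,2-diol
Product: 15 2-[(3R,6S)-7,7-dimethoxy-2,6-dimethylheptan-3-yl]-4-methylfuran
Conditions: (Ph3P)AuCl (2 mol %), AgOTf (2 mol %), 4 Å molecular sieves, THF, 0 °C → rt
Reagents that add atoms: none
Why: Cationic gold activates the alkyne for 5-endo-dig attack of the primary hydroxyl on the chain-bearing carbon, and the tertiary alcohol then leaves as water (cyclodehydration of 3-alkyne-1,2-diols to furans); this places the chain at C2 and methyl at C4 without a regiochemical choice, while the sieves bind the water and protect the acetal.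

Step 8
Reactants: 14 (5R,8S)-9,9-dimethoxy-2,8-dimethyl-5-(propan-2-yl)non-3-yne-1,2-diol
Product: 16 2-[(3R,6S)-7,7-dimethoxy-2,6-dimethylheptan-3-yl]-3-iodo-4-methylfuran
Conditions: I2 (3 equiv), NaHCO3 (3 equiv), MeCN, 0 °C → rt; aq. Na2S2O3
Reagents that add atoms: iodine, II
Why: Iodonium activation of the same alkyne triggers the 5-endo-dig iodocyclisation and spontaneous dehydration known for 3-alkyne-1,2-diols, so iodine ends on the beta carbon between chain and methyl, a position that direct halogenation of a furan with a free alpha carbon cannot reach.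

Step 9
Reactants: 15 2-[(3R,6S)-7,7-dimethoxy-2,6-dimethylheptan-3-yl]-4-methylfuran; 16 2-[(3R,6S)-7,7-dimethoxy-2,6-dimethylheptan-3-yl]-3-iodo-4-methylfuran
Product: 19 5,2'-bis[(3R,6S)-7,7-dimethoxy-2,6-dimethylheptan-3-yl]-3,4'-dimethyl-2,3'-bifuran, via furyllithium 17 (not isolated), via furylzinc chloride 18 (not isolated)
Conditions: 15, n-BuLi (1.1 equiv), THF, −78 → 0 °C; ZnCl2 (1.2 equiv), 0 °C → rt; 16, Pd2(dba)3 (2.5 mol %), SPhos (10 mol %), 50 °C
Reagents that add atoms: none
Why: n-BuLi removes the only alpha proton of 15, transmetalation gives a furylzinc chloride that tolerates the acetals, and Negishi coupling with the beta-iodofuran on zerovalent palladium carrying a bulky biarylphosphine forms the hindered furan–furan bond (the future C7–C5' bond) without touching a stereocentre.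

Step 10
Reactants: 19 5,2'-bis[(3R,6S)-7,7-dimethoxy-2,6-dimethylheptan-3-yl]-3,4'-dimethyl-2,3'-bifuran
Product: 20 5,2'-bis[(3R,6S)-2,6-dimethyl-7-oxoheptan-3-yl]-3,4'-dimethyl-2,3'-bifuran
Conditions: pyridinium p-toluenesulfonate (20 mol %), acetone–H2O (9:1), 40 °C
Reagents that add atoms: water, O
Why: Mild acid-catalysed acetal hydrolysis frees both aldehydes under conditions too weak to open the alkylated furans or to enolise the alpha-methyl aldehydes to a relevant degree.

Step 11
Reactants: 20 5,2'-bis[(3R,6S)-2,6-dimethyl-7-oxoheptan-3-yl]-3,4'-dimethyl-2,3'-bifuran; 8 dimethyl (1-diazo-2-oxopropyl)phosphonate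
Product: 21 5,2'-bis[(3R,6S)-2,6-dimethyloct-7-yn-3-yl]-3,4'-dimethyl-2,3'-bifuran
Conditions: 8 (3 equiv), K2CO3 (4 equiv), MeOH–THF, 0 °C → rt
Reagents that add atoms: dimethyl (1-diazo-2-oxopropyl)phosphonate 8, COP(=O)(OC)C(=[N+]=[N-])C(C)=O
Why: A twofold Ohira–Bestmann homologation converts both aldehydes into terminal alkynes under carbonate in methanol, a medium in which alpha-methyl-branched aliphatic aldehydes are expected to keep their configuration, so the future C1 and C1' are retained.

Step 12
Reactants: 21 5,2'-bis[(3R,6S)-2,6-dimethyloct-7-yn-3-yl]-3,4'-dimethyl-2,3'-bifuran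
Product: 23 target CNP0145304.1 (C7–C5' linked dimer of (1S,4R)-8-hydroxycalamenene), via half-cyclised furyl phenol 22 (not isolated)
Conditions: (Ph3P)AuNTf2 (10 mol %), CH2Cl2 (0.01 M), rt → 40 °C
Reagents that add atoms: none
Why: (Ph3P)Au+ binds each terminal alkyne, the tether-bearing furan carbon attacks the internal alkyne carbon (C4a–C8a, C4a'–C8a'), the cyclopropyl gold carbene so formed opens with loss of the furan C–O bond to a dienyl carbonyl gold carbene (a ketone in unit A, an aldehyde in unit B), the carbonyl oxygen adds to the carbene carbon to give an oxepine, its arene oxide valence isomer holds the new C7–C8 (C7'–C8') bond, and epoxide opening with loss of the C8 (C8') proton gives the phenol. The closest known reaction is the gold-catalysed furan–yne phenol synthesis of 2-tethered furans with terminal alkynes, which tolerates four-atom tethers and bulky aryl groups on the furan alpha carbon; it is used here twice in one molecule, the less shielded furan A being expected to react first via 22. Each six-membered carbocycle closes 6-exo-dig, and each benzene ring closes by O–C8 bond formation to the seven-membered oxepine followed by its 6π electrocyclisation. No stereocentre is created: C1, C4, C1' and C4' sit on the tethers and are not ionised under these neutral conditions, and only the C7–C5' axis is frozen, with the adjacent C4' centre as the sole possible source of bias. The step needs each alkyne to pair with its own furan, which six-membered against medium-ring transition states secure, and it needs both arene oxides to open at the C7–O (C7'–O) bond: in unit A C7 carries ring B, so the cation is tertiary and only C8 has a proton to lose, whereas in unit B, where C7' bears hydrogen, the outcome rests on delocalisation of the charge onto C5' (donor ring A attached) and C8a' and on the usual preference of alpha-unsubstituted furans for the phenol next to the fusion. High dilution keeps the free alpha C–H of furan B from adding to an alkyne of a second molecule.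

Compound list
1 | (1S,2R,5S)-(+)-menthol | CC(C)[C@H]1CC[C@H](C)C[C@@H]1O | starting material
2 | (2R,5S)-(+)-menthone | CC(C)[C@H]1CC[C@H](C)CC1=O | intermediate
3 | lithium (3S,6R)-3-methyl-6-(propan-2-yl)cyclohex-1-en-1-olate | CC(C)[C@H]1CC[C@H](C)C=C1O[Li] | intermediate
4 | trimethyl{[(3S,6R)-3-methyl-6-(propan-2-yl)cyclohex-1-en-1-yl]oxy}silane | CC(C)[C@H]1CC[C@H](C)C=C1O[Si](C)(C)C | intermediate
5 | (2R,5S)-5-methyl-6-oxo-2-(propan-2-yl)hexanoic acid | CC(C)[C@@H](CC[C@H](C)C=O)C(=O)O | intermediate
6 | (2R,5S)-6,6-dimethoxy-5-methyl-2-(propan-2-yl)hexanoic acid | CC(C)[C@@H](CC[C@H](C)C(OC)OC)C(=O)O | intermediate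
7 | methyl (2R,5S)-6,6-dimethoxy-5-methyl-2-(propan-2-yl)hexanoate | CC(C)[C@@H](CC[C@H](C)C(OC)OC)C(=O)OC | intermediate
8 | dimethyl (1-diazo-2-oxopropyl)phosphonate | COP(=O)(OC)C(=[N+]=[N-])C(C)=O | starting material
9 | (2R,5S)-6,6-dimethoxy-5-methyl-2-(propan-2-yl)hexanal | CC(C)[C@@H](CC[C@H](C)C(OC)OC)C=O | intermediate
10 | (3R,6S)-7,7-dimethoxy-6-methyl-3-(propan-2-yl)hept-1-yne | CC(C)[C@@H](CC[C@H](C)C(OC)OC)C#C | intermediate
11 | 1-[(tert-butyldimethylsilyl)oxy]propan-2-one | CC(=O)CO[Si](C)(C)C(C)(C)C | starting material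
12 | lithium acetylide of 10 | CC(C)[C@@H](CC[C@H](C)C(OC)OC)C#C[Li] | intermediate
13 | lithium alkoxide of (5R,8S)-1-[(tert-butyldimethylsilyl)oxy]-9,9-dimethoxy-2,8-dimethyl-5-(propan-2-yl)non-3-yn-2-ol (both C2 epimers) | CC(C)[C@@H](CC[C@H](C)C(OC)OC)C#CC(C)(O[Li])CO[Si](C)(C)C(C)(C)C | intermediate
14 | (5R,8S)-9,9-dimethoxy-2,8-dimethyl-5-(propan-2-yl)non-3-yne-1,2-diol (both C2 epimers) | CC(C)[C@@H](CC[C@H](C)C(OC)OC)C#CC(C)(O)CO | intermediate
15 | 2-[(3R,6S)-7,7-dimethoxy-2,6-dimethylheptan-3-yl]-4-methylfuran | CC(C)[C@@H](CC[C@H](C)C(OC)OC)c1cc(C)co1 | intermediate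
16 | 2-[(3R,6S)-7,7-dimethoxy-2,6-dimethylheptan-3-yl]-3-iodo-4-methylfuran | CC(C)[C@@H](CC[C@H](C)C(OC)OC)c1occ(C)c1I | intermediate
17 | {5-[(3R,6S)-7,7-dimethoxy-2,6-dimethylheptan-3-yl]-3-methylfuran-2-yl}lithium | CC(C)[C@@H](CC[C@H](C)C(OC)OC)c1cc(C)c([Li])o1 | intermediate
18 | {5-[(3R,6S)-7,7-dimethoxy-2,6-dimethylheptan-3-yl]-3-methylfuran-2-yl}zinc chloride | CC(C)[C@@H](CC[C@H](C)C(OC)OC)c1cc(C)c([Zn]Cl)o1 | intermediate
19 | 5,2'-bis[(3R,6S)-7,7-dimethoxy-2,6-dimethylheptan-3-yl]-3,4'-dimethyl-2,3'-bifuran | CC(C)[C@@H](CC[C@H](C)C(OC)OC)c1cc(C)c(o1)-c1c(C)coc1[C@@H](C(C)C)CC[C@H](C)C(OC)OC | intermediate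
20 | 5,2'-bis[(3R,6S)-2,6-dimethyl-7-oxoheptan-3-yl]-3,4'-dimethyl-2,3'-bifuran | CC(C)[C@@H](CC[C@H](C)C=O)c1cc(C)c(o1)-c1c(C)coc1[C@@H](C(C)C)CC[C@H](C)C=O | intermediate
21 | 5,2'-bis[(3R,6S)-2,6-dimethyloct-7-yn-3-yl]-3,4'-dimethyl-2,3'-bifuran | C#C[C@@H](C)CC[C@H](C(C)C)c1cc(C)c(o1)-c1c(C)coc1[C@@H](C(C)C)CC[C@H](C)C#C | intermediate
22 | (5R,8S)-2-{2-[(3R,6S)-2,6-dimethyloct-7-yn-3-yl]-4-methylfuran-3-yl}-3,8-dimethyl-5-(propan-2-yl)-5,6,7,8-tetrahydronaphthalen-1-ol | Cc1cc2c(c(O)c1-c1c(C)coc1[C@@H](C(C)C)CC[C@H](C)C#C)[C@@H](C)CC[C@@H]2C(C)C | intermediate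
23 | CNP0145304.1, (5R,8S)-2-[(5S,8R)-4-hydroxy-2,5-dimethyl-8-(propan-2-yl)-5,6,7,8-tetrahydronaphthalen-1-yl]-3,8-dimethyl-5-(propan-2-yl)-5,6,7,8-tetrahydronaphthalen-1-ol | Cc1cc2c(c(O)c1-c1c(C)cc(O)c3c1[C@@H](C(C)C)CC[C@@H]3C)[C@@H](C)CC[C@@H]2C(C)C | target

Total step count: 12. Longest linear sequence: 11 (steps 1–6, step 7 or 8, steps 9–12).

Steps most likely to fail

1. Step 12.
- What may go wrong: the second cyclisation must engage the fully substituted, tether-bearing double bond of furan B, which is shielded by ring A and by the isopropyl-bearing C4'. Slow attack would let the catalyst decay and let the free alpha C–H of furan B add to alkynes of other molecules. Opening of the unit B arene oxide at the C8'–O bond instead of the C7'–O bond would move the hydroxyl to C7'.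
- Fallback: it sets out from 15 and returns at 23, taking the ring formation apart from the biaryl bond. Pyridinium p-toluenesulfonate in wet acetone should free (2S,5R)-2,6-dimethyl-5-(4-methylfuran-2-yl)heptanal F1. Reagent 8 with K2CO3 in MeOH should give 2-[(3R,6S)-2,6-dimethyloct-7-yn-3-yl]-4-methylfuran F2, whose reacting furan double bond carries only hydrogen next to the tether. (Ph3P)AuNTf2 in CH2Cl2 should convert it into (1S,4R)-8-hydroxycalamenene F3, where any isomeric phenol can still be removed at a simple stage. An oxidative phenol coupling (di-tert-butyl peroxide, chlorobenzene, 130 °C) then joins C7 of one molecule (ortho to OH) to C5 of another (para to OH). 23 would have to be separated from the C7–C7' and C5–C5' dimers.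

2. Step 9.
- What may go wrong: transmetalation and reductive elimination at the iodide flanked by a secondary alkyl group and a methyl group may be slow, so that protodemetalation and homocoupling of the alpha-furyl metal take over.
- Fallback: it sets out from 15 and 16 and returns at 19, with the polarity reversed. NBS in DMF at 0 °C should brominate the free alpha carbon of 15 to 2-bromo-5-[(3R,6S)-7,7-dimethoxy-2,6-dimethylheptan-3-yl]-3-methylfuran F4, a fast partner in oxidative addition. iPrMgCl·LiCl in THF at −20 °C should exchange the iodine of 16 to {2-[(3R,6S)-7,7-dimethoxy-2,6-dimethylheptan-3-yl]-4-methylfuran-3-yl}magnesium chloride F5. 2-Isopropoxy-4,4,5,5-tetramethyl-1,3,2-dioxaborolane turns it into 2-{2-[(3R,6S)-7,7-dimethoxy-2,6-dimethylheptan-3-yl]-4-methylfuran-3-yl}-4,4,5,5-tetramethyl-1,3,2-dioxaborolane F6, a beta-furyl boronate far less prone to protodeboronation than an alpha-furyl metal. Suzuki–Miyaura coupling of the two (Pd(OAc)2, SPhos, K3PO4, THF–H2O, 50 °C) should give 19.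

3. Step 5.
- What may go wrong: over-reduction of the ester to the alcohol, and partial epimerisation of the hindered alpha-isopropyl aldehyde while it waits in carbonate/methanol for a slow homologation.
- Fallback: it sets out from 7 and returns at 12, with no basic medium while the aldehyde is present. LiAlH4 in Et2O at 0 °C should give (2R,5S)-6,6-dimethoxy-5-methyl-2-(propan-2-yl)hexan-1-ol F7. Dess–Martin periodinane buffered with NaHCO3 gives aldehyde 9, now isolated. CBr4, PPh3 and Et3N in CH2Cl2 at 0 °C (first stage of the Corey–Fuchs sequence) give (3R,6S)-1,1-dibromo-7,7-dimethoxy-6-methyl-3-(propan-2-yl)hept-1-ene F8. n-BuLi (2.1 equiv) in THF at −78 °C converts it directly into acetylide 12, which is treated with 11 as in step 6.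

Further compounds
F1 | step 12 | (2S,5R)-2,6-dimethyl-5-(4-methylfuran-2-yl)heptanal | CC(C)[C@@H](CC[C@H](C)C=O)c1cc(C)co1
F2 | step 12 | 2-[(3R,6S)-2,6-dimethyloct-7-yn-3-yl]-4-methylfuran | CC(C)[C@@H](CC[C@H](C)C#C)c1cc(C)co1
F3 | step 12 | (1S,4R)-8-hydroxycalamenene, (5R,8S)-3,8-dimethyl-5-(propan-2-yl)-5,6,7,8-tetrahydronaphthalen-1-ol | Cc1cc2c(c(O)c1)[C@@H](C)CC[C@@H]2C(C)C
F4 | step 9 | 2-bromo-5-[(3R,6S)-7,7-dimethoxy-2,6-dimethylheptan-3-yl]-3-methylfuran | CC(C)[C@@H](CC[C@H](C)C(OC)OC)c1cc(C)c(Br)o1
F5 | step 9 | {2-[(3R,6S)-7,7-dimethoxy-2,6-dimethylheptan-3-yl]-4-methylfuran-3-yl}magnesium chloride | CC(C)[C@@H](CC[C@H](C)C(OC)OC)c1occ(C)c1[Mg]Cl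
F6 | step 9 | 2-{2-[(3R,6S)-7,7-dimethoxy-2,6-dimethylheptan-3-yl]-4-methylfuran-3-yl}-4,4,5,5-tetramethyl-1,3,2-dioxaborolane | CC(C)[C@@H](CC[C@H](C)C(OC)OC)c1occ(C)c1B1OC(C)(C)C(C)(C)O1
F7 | step 5 | (2R,5S)-6,6-dimethoxy-5-methyl-2-(propan-2-yl)hexan-1-ol | CC(C)[C@@H](CC[C@H](C)C(OC)OC)CO
F8 | step 5 | (3R,6S)-1,1-dibromo-7,7-dimethoxy-6-methyl-3-(propan-2-yl)hept-1-ene | CC(C)[C@@H](CC[C@H](C)C(OC)OC)C=C(Br)Br
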